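Readings and results come from a simulation for substances that don't exist; the scatter is artificial.

Tuesday's flask slows with E still at 21.4% at 80.0 s.

| flask | E | Q | X | remark | time |
|---|---|---|---|---|---|
| Tuesday's | 2.0 × 10⁻⁴ M | 1.3 equiv | 1 mol% | run made earlier |  |
| Sunday's | 2.0 × 10⁻⁴ M | 0.65 equiv | 1 mol% | run made earlier |  |
| Thursday's | 2.0 × 10⁻⁴ M | 2.6 equiv | 1 mol% | run made earlier |  |
| Saturday's | 2.0 × 10⁻⁴ M | 1.3 equiv | 1.5 mol% | run made earlier |  |
| eta | 2.0 × 10⁻⁴ M | 1.30 equiv (in portions, 3, over 1.5 min) | 1 mol% | first portion at the start, last at 1.5 min | 2.0 min |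
| zeta | 2.0 × 10⁻⁴ M (fed, over 1.5 min) | 1.30 equiv | 1 mol% | all else is in the flask from the start; the feed brings no volume worth counting | 2.0 min |
| alpha | 2.0 × 10⁻⁴ M (fed, over 10 s) | 1.30 equiv | 1 mol% | all else is in the flask from the start; the feed brings no volume worth counting | 2.0 min |
| theta | 2.0 × 10⁻⁴ M | 1.30 equiv (fed, over 1.5 min) | 1 mol% | all else is in the flask from the start; the feed brings no volume worth counting | 2.0 min |
| gamma | 2.0 × 10⁻⁴ M | 1.30 equiv | 1 mol% | everything together at the start | 2.0 min |

| run | time / s | G / % | E / % |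
|---|---|---|---|
| Tuesday's | 10.0 | 19.7 | 66.0 |
| Tuesday's | 15.0 | 29.9 | 56.7 |
| Tuesday's | 25.0 | 45.7 | 43.5 |
| Tuesday's | 40.0 | 58.4 | 32.1 |
| Tuesday's | 60.0 | 67.4 | 25.3 |
| Tuesday's | 80.0 | 71.6 | 21.4 |
| Sunday's | 10.0 | 16.6 | 68.4 |
| Sunday's | 15.0 | 25.0 | 59.3 |
| Sunday's | 25.0 | 37.6 | 47.6 |
| Sunday's | 40.0 | 48.1 | 37.2 |
| Sunday's | 80.0 | 59.6 | 26.5 |
| Sunday's | 120 | 62.5 | 23.5 |
| Thursday's | 10.0 | 21.8 | 64.0 |
| Thursday's | 15.0 | 32.8 | 54.5 |
| Thursday's | 25.0 | 48.5 | 41.4 |
| Thursday's | 40.0 | 61.7 | 30.1 |
| Thursday's | 80.0 | 73.3 | 21.2 |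
| Thursday's | 120 | 76.7 | 18.4 |
| Saturday's | 25.0 | 63.2 | 28.4 |
| Saturday's | 50.0 | 80.8 | 14.7 |
| Saturday's | 80.0 | 86.8 | 10.3 |
| Saturday's | 90.0 | 87.4 | 8.9 |
| Saturday's | 120 | 89.4 | 8.7 |

(standard deviation of a reading: 0.3 percentage points)

- a reading or a percentage of G counts all its forms, free or not

1. the best flask by amount of G, in percent of the E charged; "all alike" if 1.5 percentage points covers them all (eta / zeta / alpha / theta / gamma / all alike)
2. amount of G at the end, in percent of the E charged, eta
3. amount of G at the end, in percent of the E charged, zeta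
4. amount of G at the end, in percent of the E charged, alpha
5. amount of G at the end, in percent of the E charged, theta
6. amount of G at the end, in percent of the E charged, gamma

With twice the Q, Thursday's E at 80.0 s stands at 21.2%, beside Tuesday's 21.4%, so the fading thing is taken to be X, with E falling pseudo-first-order on a dying catalyst. Tuesday's ln(1/fraction of E left) is 1.14 at 40.0 s and 1.54 at 80.0 s. The second stretch therefore yields 0.357 of the first, which gives X a lifetime, as read from these readings, of 38.8 s. The series sums to 1.77: the catalyst budget, the total of ln(1/fraction of E left) that a fresh charge of 1 mol% of X can do. Scaled to Saturday's X, it leaves 7.97% of E at 120 s, against a reading of 8.7%.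

Gamma is the zero of the scale: its E meets 1.69 of budget and keeps 18.5%. Zeta's slices, taken at the start, middle and end of the feed, meet 1.69, 0.474 and 0.0936, assuming X dies with or without E. Weighted 1, 4, 1, they keep 59.8% of E.

Tuesday's E and G together fall short of the charge by 7.00% at 80.0 s, and this gap is taken to be an intermediate J on the way from E to G. Subtracting that J would give zeta 33.2% of G, and that is the weak link, since J from zeta's last slice meets a budget of 0.0936, less than gamma's 1.69. Reforged: at 25.0 s, Tuesday's E over J gives J a pace, called ρ, of 5.03 times that of E. A slice with budget w then ends as G to the fraction 1 − (ρ·exp(−w) − exp(−ρw))/(ρ − 1). This gives gamma 76.9% and zeta 29.5%. Sunday's flask, with half the Q of Tuesday's, stands 10 percentage points lower in G at 40.0 s, so eta and theta, short of Q early, are put within about that distance below gamma, and gamma is the choice.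

The forecast says gamma is best, with eta 58%, zeta 30%, alpha 70%, theta 55% and gamma 75%, on the grounds that “Late-arriving E or Q therefore meets dead catalyst”. It parts from the reckoning above on eta and theta.

The flasks give eta 71.5%, zeta 27.0%, alpha 69.0%, theta 72.2% and gamma 75.4%, with gamma best. Eta and theta stand 14 points and 17 points above the forecast.

    E + X ⇌ X + J (K = 3.80, k = 28000 M⁻¹ s⁻¹)
    X + J ⇌ D (K = 66000 M⁻¹, k = 1.30 × 10⁵ M⁻¹ s⁻¹)
    Q + D → X + G (k = 87000 M⁻¹ s⁻¹)
    X → L (k = 0.0300 s⁻¹)
    Z ⇌ G, rate k5*(cs5 - [G]) while solid is left; crystals form when [G] > cs5 (solubility = 0.160 mM, k = 26.0 s⁻¹)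

In zeta the half-life of E by the forward rate of its step with X alone grows from 0.88 min at 0.797 min to 6.6 min at 2.00 min, a factor of 7.50, while the reckoned budget shrinks by a factor of 6.43 over that span. The later half-life is longer than the 2.0 min of the run, and zeta ends with E at 61.8%, beside 59.8% from its slices. Scaled to the 0.6 mol% of X in a neighbour of zeta, the same slices keep 72.0% of E, and that neighbour flask ends with 73.3%.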